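The plan cuts ring C of the flavanone at two bonds to ring A, O1–C8a and C4–C4a, so ring A is delivered as an aryne. In one fluoride-triggered operation the C2 hydroxyl of an enantiopure 3-aryl-3-hydroxypropanoate adds to the aryne and the aryl carbanion so formed acylates on the ester, closing ring C with the C2 stereocentre untouched. The step exploits the 1,3 relationship of O1 and C4 in ring C and the C5 oxygen of ring A beside C4a, which polarises the aryne so that oxygen enters at C8a. The precursor is an open-chain hydroxy ester bearing the benzylated kaempferol 3-O-aryl ether, partnered with a silylaryl triflate.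

Key step: step 10

Remark: flavanone numbering is used for the target (ring A = C4a to C8a, ring C = O1 to C4, ring B = the 2-aryl group); apigenin and 2-(benzyloxy)-4-methoxybenzaldehyde are taken as purchasable.

Step 1
Reactants: 1 apigenin
Product: 2 tri-O-benzylapigenin
Conditions: BnBr (4.5 equiv), K2CO3, Bu4NI (cat.), DMF, 80 °C
Reagents that add atoms: benzyl bromide BrCc1ccccc1
Why: Williamson etherification of all three phenols, the chelated 5-OH being forced by excess bromide and heat, so that no free phenol can later add to the aryne.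

Step 2
Reactants: 2 tri-O-benzylapigenin
Product: 4 tri-O-benzylkaempferol, via flavone epoxide 3 (not isolated)
Conditions: DMDO (acetone solution), CH2Cl2, 0 °C; then p-TsOH (cat.), rt
Reagents that add atoms: dimethyldioxirane CC1(C)OO1
Why: Epoxidation of the electron-rich C2=C3 enol-ether bond of the flavone by DMDO, then acid-catalysed opening of the epoxide with loss of the C3 proton, should give the flavonol (flavone C3 hydroxylation).

Step 3
Reactants: 4 tri-O-benzylkaempferol; 5 p-fluorobenzaldehyde
Product: 6 kaempferol aryl ether aldehyde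
Conditions: K2CO3, DMF, 100 °C
Reagents that add atoms: none
Why: Nucleophilic aromatic substitution (SNAr), in which the acidic 3-OH is deprotonated and its oxygen displaces fluoride para to the formyl group through a Meisenheimer adduct.

Step 4
Reactants: 6 kaempferol aryl ether aldehyde; 7 ethyl diazoacetate
Product: 8 β-keto ester
Conditions: SnCl2 (10 mol %), CH2Cl2, rt
Reagents that add atoms: none
Why: Roskamp reaction, in which the diazo carbon adds to the SnCl2-activated aldehyde and a 1,2-hydride shift with loss of N2 gives the β-keto ester.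

Step 5
Reactants: 8 β-keto ester
Product: 9 (S)-β-hydroxy ester
Conditions: H2 (50 atm), RuCl2[(R)-BINAP] (1 mol %), EtOH/CH2Cl2, 50 °C
Reagents that add atoms: none
Why: Noyori asymmetric hydrogenation of a β-keto ester, in which hydride is delivered inside the ruthenium keto-ester chelate and the (R)-BINAP ligand is expected to give the S carbinol for an aryl ketone of this type (aryl outranks CH2CO2Et), while benzyl ethers and the chromone are inert to the ruthenium hydride.

Step 6
Reactants: 10 O-benzyl-4-methoxysalicylaldehyde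
Product: 12 2-(benzyloxy)-4-methoxyphenol, via aryl formate 11 (not isolated)
Conditions: mCPBA, CH2Cl2, 0 °C to rt; then K2CO3 (cat.), MeOH, rt
Reagents that add atoms: 3-chloroperoxybenzoic acid OOC(=O)c1cccc(Cl)c1
Why: Baeyer–Villiger (Dakin-type) oxidation, in which the electron-rich aryl group migrates to oxygen and the resulting formate is methanolysed in the same flask.

Step 7
Reactants: 12 2-(benzyloxy)-4-methoxyphenol
Product: 13 aryl N-isopropylcarbamate
Conditions: i-PrNCO, Et3N (cat.), CH2Cl2, rt
Reagents that add atoms: isopropyl isocyanate CC(C)N=C=O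
Why: Addition of the phenol to the isocyanate gives a carbamate that serves as a directing group for metalation and can later be removed under mild base.

Step 8
Reactants: 13 aryl N-isopropylcarbamate
Product: 17 ortho-silyl carbamate, via N-silyl carbamate 14 (not isolated), via aryllithium 15 (not isolated), via N-silyl C-silyl carbamate 16 (not isolated)
Conditions: TBSOTf, TMEDA, Et2O, 0 °C to rt; n-BuLi, TMEDA, −78 °C; TMSCl, −78 °C to rt; aq NaHSO4
Reagents that add atoms: chlorotrimethylsilane C[Si](C)(C)Cl
Why: Directed ortho-metalation, in which the N-silylated carbamate steers n-BuLi to C6, the only free ortho carbon (the other carries OBn), TMSCl traps the aryllithium and the N-silyl group is lost on work-up.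

Step 9
Reactants: 17 ortho-silyl carbamate
Product: 19 silylaryl triflate, via silyl phenol 18 (not isolated)
Conditions: DBU, Et2NH, MeCN, 40 °C; then PhNTf2, rt
Reagents that add atoms: N-phenylbis(trifluoromethanesulfonimide) O=S(=O)(N(c1ccccc1)S(=O)(=O)C(F)(F)F)C(F)(F)F
Why: DBU-induced E1cB loss of isopropyl isocyanate (trapped by Et2NH as a urea) frees the phenoxide, which is triflated by PhNTf2 to give the o-silylaryl triflate aryne precursor.

Step 10
Reactants: 9 (S)-β-hydroxy ester; 19 silylaryl triflate
Product: 21 benzyl-protected (2S)-flavanone, via aryne 20 (not isolated)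
Conditions: KF, 18-crown-6, THF, −20 °C to rt; 19 (2 equiv) added slowly
Reagents that add atoms: none
Why: Proposed new method: fluoride attacks silicon of 19 and triflate leaves to give aryne 20, the fluoride-activated C2 hydroxyl of 9 adds to C8a (the aryne carbon remote from the benzyloxy group, because the C5–O bond best stabilises the carbanion developing at the adjacent C4a), and this carbanion attacks the ester carbonyl and expels ethoxide, which takes up the hydroxyl proton so that the medium stays near neutral and both O1–C8a and C4–C4a form in one flask. The closest known reactions are the fluoride-induced annulation of arynes with salicylate esters to xanthones, the O–H insertion of aliphatic alcohols into arynes with capture of the aryl anion by carbonyl electrophiles, and the Parham cycloacylation to chroman-4-ones. Ring C closes by 6-exo-trig attack of the C4a carbanion on the ester carbonyl. No stereocentre is formed, since C2 was set in step 5 and neither new bond touches it, so the S configuration should be carried over. The step needs regioselectivity at the aryne (secured by the C5 benzyloxy group next to the triple bond), acylation faster than protonation of the carbanion (favoured by the six-membered transition state, aprotic THF and low temperature) and a single nucleophile (all phenols are benzylated). Low temperature and the absence of strong base should guard against retro-aldol cleavage of 9 and base-induced ring opening of the flavanone.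

Step 11
Reactants: 21 benzyl-protected (2S)-flavanone
Product: 22 target CNP0173006.1
Conditions: H2 (1 atm), Pd/C (10 wt %), EtOAc/THF, rt
Reagents that add atoms: none
Why: Hydrogenolysis of the four aryl benzyl ethers under neutral conditions, which avoids the acid- or base-induced ring opening that would racemise C2, while the aryl ketone and the chromone should not be reduced at this pressure and temperature.

Compound list
1 | apigenin, 5,7-dihydroxy-2-(4-hydroxyphenyl)-4H-chromen-4-one | O=c1cc(-c2ccc(O)cc2)oc2cc(O)cc(O)c12 | starting material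
2 | tri-O-benzylapigenin, 5,7-bis(benzyloxy)-2-[4-(benzyloxy)phenyl]-4H-chromen-4-one | O=c1cc(-c2ccc(OCc3ccccc3)cc2)oc2cc(OCc3ccccc3)cc(OCc3ccccc3)c12 | intermediate
3 | racemic 2,3-epoxide of 2, 5,7-bis(benzyloxy)-1a-[4-(benzyloxy)phenyl]-1a,7a-dihydro-7H-oxireno[2,3-b]chromen-7-one | O=C1C2OC2(c2ccc(OCc3ccccc3)cc2)Oc2cc(OCc3ccccc3)cc(OCc3ccccc3)c12 | intermediate (not isolated)
4 | tri-O-benzylkaempferol, 5,7-bis(benzyloxy)-2-[4-(benzyloxy)phenyl]-3-hydroxy-4H-chromen-4-one | O=c1c(O)c(-c2ccc(OCc3ccccc3)cc2)oc2cc(OCc3ccccc3)cc(OCc3ccccc3)c12 | intermediate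
5 | p-fluorobenzaldehyde (4-fluorobenzaldehyde) | O=Cc1ccc(F)cc1 | starting material
6 | 4-({5,7-bis(benzyloxy)-2-[4-(benzyloxy)phenyl]-4-oxo-4H-chromen-3-yl}oxy)benzaldehyde | O=Cc1ccc(Oc2c(-c3ccc(OCc4ccccc4)cc3)oc3cc(OCc4ccccc4)cc(OCc4ccccc4)c3c2=O)cc1 | intermediate
7 | ethyl diazoacetate | CCOC(=O)C=[N+]=[N-] | starting material
8 | ethyl 3-[4-({5,7-bis(benzyloxy)-2-[4-(benzyloxy)phenyl]-4-oxo-4H-chromen-3-yl}oxy)phenyl]-3-oxopropanoate | CCOC(=O)CC(=O)c1ccc(Oc2c(-c3ccc(OCc4ccccc4)cc3)oc3cc(OCc4ccccc4)cc(OCc4ccccc4)c3c2=O)cc1 | intermediate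
9 | ethyl (3S)-3-[4-({5,7-bis(benzyloxy)-2-[4-(benzyloxy)phenyl]-4-oxo-4H-chromen-3-yl}oxy)phenyl]-3-hydroxypropanoate | CCOC(=O)C[C@H](O)c1ccc(Oc2c(-c3ccc(OCc4ccccc4)cc3)oc3cc(OCc4ccccc4)cc(OCc4ccccc4)c3c2=O)cc1 | intermediate
10 | O-benzyl-4-methoxysalicylaldehyde, 2-(benzyloxy)-4-methoxybenzaldehyde | COc1ccc(C=O)c(OCc2ccccc2)c1 | starting material
11 | 2-(benzyloxy)-4-methoxyphenyl formate | COc1ccc(OC=O)c(OCc2ccccc2)c1 | intermediate (not isolated)
12 | 2-(benzyloxy)-4-methoxyphenol | COc1ccc(O)c(OCc2ccccc2)c1 | intermediate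
13 | 2-(benzyloxy)-4-methoxyphenyl N-(propan-2-yl)carbamate | COc1ccc(OC(=O)NC(C)C)c(OCc2ccccc2)c1 | intermediate
14 | 2-(benzyloxy)-4-methoxyphenyl N-[tert-butyl(dimethyl)silyl]-N-(propan-2-yl)carbamate | COc1ccc(OC(=O)N(C(C)C)[Si](C)(C)C(C)(C)C)c(OCc2ccccc2)c1 | intermediate (not isolated)
15 | 6-lithio derivative of 14 (lithium on the ring carbon ortho to the carbamate oxygen) | COc1cc([Li])c(OC(=O)N(C(C)C)[Si](C)(C)C(C)(C)C)c(OCc2ccccc2)c1 | intermediate (not isolated)
16 | 2-(benzyloxy)-4-methoxy-6-(trimethylsilyl)phenyl N-[tert-butyl(dimethyl)silyl]-N-(propan-2-yl)carbamate | COc1cc([Si](C)(C)C)c(OC(=O)N(C(C)C)[Si](C)(C)C(C)(C)C)c(OCc2ccccc2)c1 | intermediate (not isolated)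
17 | 2-(benzyloxy)-4-methoxy-6-(trimethylsilyl)phenyl N-(propan-2-yl)carbamate | COc1cc([Si](C)(C)C)c(OC(=O)NC(C)C)c(OCc2ccccc2)c1 | intermediate
18 | 2-(benzyloxy)-4-methoxy-6-(trimethylsilyl)phenol | COc1cc([Si](C)(C)C)c(O)c(OCc2ccccc2)c1 | intermediate (not isolated)
19 | 2-(benzyloxy)-4-methoxy-6-(trimethylsilyl)phenyl trifluoromethanesulfonate | COc1cc([Si](C)(C)C)c(OS(=O)(=O)C(F)(F)F)c(OCc2ccccc2)c1 | intermediate
20 | 3-(benzyloxy)-5-methoxybenzyne (3-(benzyloxy)-5-methoxy-1,2-didehydrobenzene) | COC1=CC#CC(OCc2ccccc2)=C1 | intermediate (not isolated)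
21 | (2S)-5-(benzyloxy)-2-[4-({5,7-bis(benzyloxy)-2-[4-(benzyloxy)phenyl]-4-oxo-4H-chromen-3-yl}oxy)phenyl]-7-methoxy-2,3-dihydro-4H-chromen-4-one | COc1cc(OCc3ccccc3)c2c(c1)O[C@H](c1ccc(Oc3c(-c4ccc(OCc5ccccc5)cc4)oc4cc(OCc5ccccc5)cc(OCc5ccccc5)c4c3=O)cc1)CC2=O | intermediate
22 | CNP0173006.1, (2S)-2-(4-{[5,7-dihydroxy-2-(4-hydroxyphenyl)-4-oxo-4H-chromen-3-yl]oxy}phenyl)-5-hydroxy-7-methoxy-2,3-dihydro-4H-chromen-4-one | COc1cc(O)c2c(c1)O[C@H](c1ccc(Oc3c(-c4ccc(O)cc4)oc4cc(O)cc(O)c4c3=O)cc1)CC2=O | target

Total step count: 11. Longest linear sequence: 7 steps (steps 1, 2, 3, 4, 5, 10, 11).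

Steps most likely to fail

Step 10 (bears the label). The C4a carbanion may be protonated before it acylates, which would stop the sequence at simple O-arylation. Fluoride basicity may also trigger retro-aldol cleavage of the hydroxy ester or ring opening of the flavanone, with loss of configuration at C2. The fallback uses known chemistry only and sets out from aldehyde 6. Commercial 1-(2,6-dihydroxy-4-methoxyphenyl)ethan-1-one is monobenzylated (BnBr, K2CO3, acetone, reflux; the second hydroxyl stays chelated) to 1-[2-(benzyloxy)-6-hydroxy-4-methoxyphenyl]ethan-1-one F1. Claisen–Schmidt condensation of F1 with 6 (KOH, EtOH/THF, rt) should give the 2'-hydroxychalcone F2, and oxa-Michael cyclisation (NaOAc, EtOH, reflux) the racemic flavanone F3. Kinetic resolution by asymmetric transfer hydrogenation with RuCl[(R,R)-TsDPEN](p-cymene) in HCO2H/Et3N and EtOAc, stopped near half conversion, is expected to reduce the 2R enantiomer to the cis-(2R,4R)-flavan-4-ol F4 and leave the 2S ketone. The fallback comes back to the route at 21.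

Step 8. Deprotonation at the benzylic CH2 of the benzyl ether (followed by Wittig rearrangement) or at C3 between the two ether oxygens may compete with carbamate-directed lithiation. The fallback sets out from phenol 12 and replaces directed metalation by halogen–lithium exchange. Amine-directed ortho-bromination (NBS, i-Pr2NH (cat.), CH2Cl2, 0 °C) should give 2-(benzyloxy)-6-bromo-4-methoxyphenol F5, and O-silylation (HMDS, THF, reflux) the aryl trimethylsilyl ether F6. Treatment with n-BuLi (THF, −78 °C) should bring about bromine–lithium exchange and a 1,3 O-to-C silyl shift (retro-Brook rearrangement) to the lithium salt of 18, which is quenched with Tf2O. The fallback comes back to the route at 19.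

Step 3. Substitution by the hindered, weakly nucleophilic flavonol 3-oxide at an only moderately activated fluoroarene may be slow, and long heating with carbonate invites base-induced degradation of the aldehyde and the chromone. The fallback sets out from 4 and forms the same C–O bond by copper-catalysed Ullmann-type coupling with 4-iodobenzaldehyde (CuI, N,N-dimethylglycine, Cs2CO3, dioxane, 90 °C, under nitrogen). It comes back to the route at 6 and makes no new compound (none, F0).

Further compounds
F1 | step 10 | 1-[2-(benzyloxy)-6-hydroxy-4-methoxyphenyl]ethan-1-one | CC(=O)c1c(O)cc(OC)cc1OCc1ccccc1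
F2 | step 10 | (2E)-1-[2-(benzyloxy)-6-hydroxy-4-methoxyphenyl]-3-[4-({5,7-bis(benzyloxy)-2-[4-(benzyloxy)phenyl]-4-oxo-4H-chromen-3-yl}oxy)phenyl]prop-2-en-1-one | O=C(/C=C/c1ccc(Oc2c(-c3ccc(OCc4ccccc4)cc3)oc3cc(OCc4ccccc4)cc(OCc4ccccc4)c3c2=O)cc1)c1c(O)cc(OC)cc1OCc1ccccc1
F3 | step 10 | racemic 5-(benzyloxy)-2-[4-({5,7-bis(benzyloxy)-2-[4-(benzyloxy)phenyl]-4-oxo-4H-chromen-3-yl}oxy)phenyl]-7-methoxy-2,3-dihydro-4H-chromen-4-one | COc1cc(OCc3ccccc3)c2c(c1)OC(c1ccc(Oc3c(-c4ccc(OCc5ccccc5)cc4)oc4cc(OCc5ccccc5)cc(OCc5ccccc5)c4c3=O)cc1)CC2=O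
F4 | step 10 | 5,7-bis(benzyloxy)-2-[4-(benzyloxy)phenyl]-3-{4-[(2R,4R)-5-(benzyloxy)-4-hydroxy-7-methoxy-3,4-dihydro-2H-chromen-2-yl]phenoxy}-4H-chromen-4-one | COc1cc(OCc3ccccc3)c2c(c1)O[C@@H](c1ccc(Oc3c(-c4ccc(OCc5ccccc5)cc4)oc4cc(OCc5ccccc5)cc(OCc5ccccc5)c4c3=O)cc1)C[C@H]2O
F5 | step 8 | 2-(benzyloxy)-6-bromo-4-methoxyphenol | COc1cc(Br)c(O)c(OCc2ccccc2)c1
F6 | step 8 | [2-(benzyloxy)-6-bromo-4-methoxyphenoxy]trimethylsilane | COc1cc(Br)c(O[Si](C)(C)C)c(OCc2ccccc2)c1
F0 | step 3 | none | none
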